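**Retrosynthetic overview**
1. Target ⇐ N-methylation/elimination to the 11(13)-methylene, epoxide-to-allylic-alcohol isomerisation (a 4,5-epoxide stores both 5-OH and the 4(15)-methylene) and angeloylation of 8-OH.
2. Ten-membered ring ⇐ C9–C10: one-flask diboration of a C7 vinyl group, Suzuki–Miyaura closure of the primary C9 boronate onto C10 of a (Z)-α-chloroenoate, oxidation of the C8 boronate.
3. Enabling feature: the homoallylic carbinol array O–C8(H)–C9H2–C10(=C1) of the carbocycle is the coupling/oxidation image of a vicinal bis(boronate), i.e. of a plain vinyl group on C7 of the trans-fused lactone ring (O, C6, C7, C11, C12).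
4. Vinyl lactone ⇐ anti conjugate addition/Mannich trapping on a butenolide ⇐ Lindlar reduction/lactonisation ⇐ hydroxyl-directed epoxidation ⇐ catalytic asymmetric propiolate addition to an (E)-enal ⇐ carboalumination of pent-4-yn-1-ol.
5. Ring order: oxirane (step 5), lactone (step 6), ten-membered carbocycle (step 10).

Key step: step 10

Remark (locants): germacrane numbering is used for all intermediates: C1–C10 ring carbons, C11–C13 lactone carbons, C14 ester carbon, C15 the carbon on C4.
Remark (assumption): the ligand enantiomers named in steps 4 and 10 are taken to give the C6 and C8 configurations drawn; if the sense of induction is the opposite, the mirror-image ligand is used.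

**Step 1**
Reactants: 1 pent-4-yn-1-ol
Product: 2 triethyl(pent-4-yn-1-yloxy)silane
Conditions: Et3SiCl, imidazole, CH2Cl2, 0 °C to rt
Reagents that add atoms: chlorotriethylsilane, CC[Si](Cl)(CC)CC
Why: Standard silylation of a primary alcohol, the triethylsilyl ether being chosen because it can later be oxidised directly to the aldehyde without a free alcohol next to the epoxide.

**Step 2**
Reactants: 2 triethyl(pent-4-yn-1-yloxy)silane
Product: 3 (2E)-3-methyl-6-[(triethylsilyl)oxy]hex-2-en-1-ol
Conditions: Me3Al, Cp2ZrCl2 (20 mol%), CH2Cl2, 0 °C to rt; n-BuLi, THF/hexane, −78 °C; (CH2O)n, rt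
Reagents that add atoms: trimethylaluminium, C[Al](C)C; paraformaldehyde (as formaldehyde), C=O
Why: Zirconium-catalysed syn-carboalumination (Negishi) puts the methyl group (C15) on C4 and aluminium on C5, and hydroxymethylation of the alanate with retention should give the E alkene with C6 cis to the methyl group.

**Step 3**
Reactants: 3 (2E)-3-methyl-6-[(triethylsilyl)oxy]hex-2-en-1-ol
Product: 4 (2E)-3-methyl-6-[(triethylsilyl)oxy]hex-2-enal
Conditions: MnO2, CH2Cl2, rt
Reagents that add atoms: none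
Why: Neutral MnO2 oxidation of a primary allylic alcohol should stop at the enal and leave the silyl ether and the alkene geometry untouched.

**Step 4**
Reactants: 4 (2E)-3-methyl-6-[(triethylsilyl)oxy]hex-2-enal
Product: 5 methyl (4R,5E)-4-hydroxy-6-methyl-9-[(triethylsilyl)oxy]non-5-en-2-ynoate
Conditions: HC≡CCO2Me, Me2Zn, (S,S)-ProPhenol (10 mol%), Ph3PO (20 mol%), toluene, 4 °C
Reagents that add atoms: methyl propiolate, C#CC(=O)OC
Why: ProPhenol/dizinc-catalysed asymmetric alkynylation of an enal, in which the chiral dinuclear zinc pocket selects the aldehyde face and so sets C6.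

**Step 5**
Reactants: 5 methyl (4R,5E)-4-hydroxy-6-methyl-9-[(triethylsilyl)oxy]non-5-en-2-ynoate
Product: 6 methyl (4S)-4-hydroxy-4-[(2R,3R)-3-methyl-3-{3-[(triethylsilyl)oxy]propyl}oxiran-2-yl]but-2-ynoate
Conditions: mCPBA, NaHCO3, CH2Cl2, 0 °C
Reagents that add atoms: 3-chloroperoxybenzoic acid, OOC(=O)c1cccc(Cl)c1
Why: Hydroxyl-directed (Henbest) epoxidation of the electron-rich trisubstituted alkene, in which allylic 1,3-strain with the cis methyl group holds C6–H in the alkene plane so that the peracid is delivered syn to the hydroxyl and the threo epoxy alcohol (C4 and C5 from C6) should result.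

**Step 6**
Reactants: 6 methyl (4S)-4-hydroxy-4-[(2R,3R)-3-methyl-3-{3-[(triethylsilyl)oxy]propyl}oxiran-2-yl]but-2-ynoate
Product: 8 (5S)-5-[(2R,3R)-3-methyl-3-{3-[(triethylsilyl)oxy]propyl}oxiran-2-yl]furan-2(5H)-one, via hydroxy Z-enoate 7 (not isolated)
Conditions: H2 (1 atm), Lindlar catalyst (Pd/CaCO3, Pb(OAc)2-poisoned), quinoline, EtOAc, rt; then toluene, 50 °C
Reagents that add atoms: none
Why: Lindlar cis-semihydrogenation of the ynoate gives the Z-enoate, whose γ-hydroxyl should close the butenolide by 5-exo-trig lactonisation with loss of methanol and without touching C6.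

**Step 7**
Reactants: 8 (5S)-5-[(2R,3R)-3-methyl-3-{3-[(triethylsilyl)oxy]propyl}oxiran-2-yl]furan-2(5H)-one
Product: 9 (3R,4S,5S)-3-[(dimethylamino)methyl]-4-ethenyl-5-[(2R,3R)-3-methyl-3-{3-[(triethylsilyl)oxy]propyl}oxiran-2-yl]oxolan-2-one
Conditions: CH2=CHMgBr, CuBr·SMe2 (20 mol%), THF, −78 °C; then Me2N=CH2 I (Eschenmoser's salt), −78 to 0 °C
Reagents that add atoms: vinylmagnesium bromide, C=C[Mg]Br; N,N-dimethylmethyleneiminium iodide, C[N+](C)=C.[I-]
Why: Copper-catalysed conjugate addition delivers the vinyl group anti to the γ-substituent of the butenolide (C7, trans-lactone), and Mannich trapping of the enolate anti to the new vinyl group stores C13 as a masked exocyclic methylene.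

**Step 8**
Reactants: 9 (3R,4S,5S)-3-[(dimethylamino)methyl]-4-ethenyl-5-[(2R,3R)-3-methyl-3-{3-[(triethylsilyl)oxy]propyl}oxiran-2-yl]oxolan-2-one
Product: 10 3-[(2R,3R)-3-{(2S,3S,4R)-4-[(dimethylamino)methyl]-3-ethenyl-5-oxooxolan-2-yl}-2-methyloxiran-2-yl]propanal
Conditions: (COCl)2, DMSO, CH2Cl2, −78 to −30 °C; Et3N, −78 °C to rt
Reagents that add atoms: none
Why: Under Swern conditions a primary triethylsilyl ether is converted directly into the aldehyde through the alkoxysulfonium ion, so no free 4,5-epoxy alcohol (prone to tetrahydrofuran formation) is ever present.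

**Step 9**
Reactants: 10 3-[(2R,3R)-3-{(2S,3S,4R)-4-[(dimethylamino)methyl]-3-ethenyl-5-oxooxolan-2-yl}-2-methyloxiran-2-yl]propanal
Product: 11 methyl (2Z)-2-chloro-5-[(2R,3R)-3-{(2S,3S,4R)-4-[(dimethylamino)methyl]-3-ethenyl-5-oxooxolan-2-yl}-2-methyloxiran-2-yl]pent-2-enoate
Conditions: Ph3P=CHCO2Me, NCS, CH2Cl2, −20 °C; then 10, rt
Reagents that add atoms: methyl (triphenylphosphoranylidene)acetate, COC(=O)C=P(c1ccccc1)(c1ccccc1)c1ccccc1; N-chlorosuccinimide, O=C1CCC(=O)N1Cl
Why: Wittig olefination with the stabilised ylide chlorinated in the flask should give the (Z)-α-chloroenoate (ester trans to the chain), which fixes the later C1=C10 geometry.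

**Step 10**
Reactants: 11 methyl (2Z)-2-chloro-5-[(2R,3R)-3-{(2S,3S,4R)-4-[(dimethylamino)methyl]-3-ethenyl-5-oxooxolan-2-yl}-2-methyloxiran-2-yl]pent-2-enoate
Product: 14 methyl (1(10)E,4R,5R,6S,7R,8R,11R)-13-(dimethylamino)-4,5-epoxy-8-hydroxygermacr-1(10)-en-12,6-olid-14-oate, via bis(boronate) 12 (not isolated), via cyclic C8 boronate 13 (not isolated)
Conditions: B2pin2, Pt(dba)3 (3 mol%), (R,R)-3,5-diethylphenyl-TADDOL phenylphosphonite (6 mol%), THF, 60 °C; then slow addition to Pd(OAc)2 (15 mol%), RuPhos (30 mol%), K3PO4, THF/H2O (50:1), 70 °C, 2 mM; then NaBO3·4H2O, rt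
Reagents that add atoms: bis(pinacolato)diboron, CC1(C)OB(OC1(C)C)B1OC(C)(C)C(C)(C)O1 (boron groups of 12 and 13); sodium perborate, [Na+].[O-]OB=O (oxygen on C8 of 14)
Why: Proposed new method: zerovalent platinum adds B2pin2 syn across C8=C9, the only monosubstituted alkene left (C4=C15 is stored as the epoxide, C11=C13 as the amine, and the chloroenoate is trisubstituted and electron-poor), with the phosphonite ligand choosing the alkene face and thereby C8. In the second stage zerovalent palladium inserts into the alkenyl C10–Cl bond, the primary C9 boronate, activated by base through the neighbouring C8 boronate, transmetalates in preference to the secondary one, and C(sp3)–C(sp2) reductive elimination from an eleven-membered palladacycle closes the ten-membered carbocycle at C9–C10 with retention of the alkene geometry (C9 cis to C2). Perborate then oxidises the remaining C8–B bond with retention to the carbinol. The closest known reactions are the intermolecular one-pot diboration/cross-coupling/oxidation of terminal alkenes with alkenyl halides and the B-alkyl Suzuki–Miyaura macrocyclisation; what is new is their union in a ring-closing mode for a medium ring. Ring closure has to beat oligomerisation, which is helped by slow addition at 2 mM and by the trans-lactone and trans-epoxide that bend C9 towards C10, and no Heck or radical path competes because the substrate holds no other free alkene within reach of C10.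

**Step 11**
Reactants: 14 methyl (1(10)E,4R,5R,6S,7R,8R,11R)-13-(dimethylamino)-4,5-epoxy-8-hydroxygermacr-1(10)-en-12,6-olid-14-oate
Product: 15 methyl (1(10)E,4R,5R,6S,7R,8R,11R)-8-(angeloyloxy)-13-(dimethylamino)-4,5-epoxygermacr-1(10)-en-12,6-olid-14-oate
Conditions: angelic acid, 2,4,6-trichlorobenzoyl chloride, Et3N, toluene, rt; then 14, 75 °C
Reagents that add atoms: angelic acid, C/C=C(/C)C(=O)O
Why: Yamaguchi-type mixed-anhydride esterification run without DMAP should acylate the only free hydroxyl (C8) while avoiding angelate-to-tiglate isomerisation.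

**Step 12**
Reactants: 15 methyl (1(10)E,4R,5R,6S,7R,8R,11R)-8-(angeloyloxy)-13-(dimethylamino)-4,5-epoxygermacr-1(10)-en-12,6-olid-14-oate
Product: 16 methyl (1(10)E,5S,6S,7R,8R,11R)-8-(angeloyloxy)-13-(dimethylamino)-5-hydroxygermacra-1(10),4(15)-dien-12,6-olid-14-oate
Conditions: Cp2TiCl2, Mn, THF, rt (gives Cp2TiCl); then 15; aq NaH2PO4
Reagents that add atoms: none
Why: Trivalent titanium (Cp2TiCl) opens the epoxide homolytically at the tertiary carbon C4 (Nugent–RajanBabu opening), and loss of a C15 hydrogen from the radical through a second Cp2TiCl should give the exocyclic alkene while the C5–O bond, and with it the C5 configuration, is never broken.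

**Step 13**
Reactants: 16 methyl (1(10)E,5S,6S,7R,8R,11R)-8-(angeloyloxy)-13-(dimethylamino)-5-hydroxygermacra-1(10),4(15)-dien-12,6-olid-14-oate
Product: 18 methyl (1(10)E,5S,6S,7R,8R)-8-(angeloyloxy)-5-hydroxygermacra-1(10),4(15),11(13)-trien-12,6-olid-14-oate (CNP0163095.1), via trimethylammonium iodide 17 (not isolated)
Conditions: MeI, THF/MeOH, rt; then aq NaHCO3, EtOAc, rt
Reagents that add atoms: iodomethane, CI (N-methyl group of 17, lost again as trimethylamine)
Why: Exhaustive N-methylation followed by E1cB (Hofmann-type) loss of trimethylamine from the β-ammonio lactone should unveil the α-methylene-γ-butyrolactone under conditions that spare the angelate, the enoate and the free C5 hydroxyl.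

**Compound list**
1 | pent-4-yn-1-ol | C#CCCCO | starting material
2 | triethyl(pent-4-yn-1-yloxy)silane | C#CCCCO[Si](CC)(CC)CC | intermediate
3 | (2E)-3-methyl-6-[(triethylsilyl)oxy]hex-2-en-1-ol | OC/C=C(\C)CCCO[Si](CC)(CC)CC | intermediate
4 | (2E)-3-methyl-6-[(triethylsilyl)oxy]hex-2-enal | O=C/C=C(\C)CCCO[Si](CC)(CC)CC | intermediate
5 | methyl (4R,5E)-4-hydroxy-6-methyl-9-[(triethylsilyl)oxy]non-5-en-2-ynoate | COC(=O)C#C[C@H](O)/C=C(\C)CCCO[Si](CC)(CC)CC | intermediate
6 | methyl (4S)-4-hydroxy-4-[(2R,3R)-3-methyl-3-{3-[(triethylsilyl)oxy]propyl}oxiran-2-yl]but-2-ynoate | COC(=O)C#C[C@H](O)[C@H]1O[C@]1(C)CCCO[Si](CC)(CC)CC | intermediate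
7 | methyl (2Z,4S)-4-hydroxy-4-[(2R,3R)-3-methyl-3-{3-[(triethylsilyl)oxy]propyl}oxiran-2-yl]but-2-enoate | COC(=O)/C=C\[C@H](O)[C@H]1O[C@]1(C)CCCO[Si](CC)(CC)CC | intermediate
8 | (5S)-5-[(2R,3R)-3-methyl-3-{3-[(triethylsilyl)oxy]propyl}oxiran-2-yl]furan-2(5H)-one | CC[Si](CC)(CC)OCCC[C@@]1(C)O[C@@H]1[C@H]2OC(=O)C=C2 | intermediate
9 | (3R,4S,5S)-3-[(dimethylamino)methyl]-4-ethenyl-5-[(2R,3R)-3-methyl-3-{3-[(triethylsilyl)oxy]propyl}oxiran-2-yl]oxolan-2-one | CC[Si](CC)(CC)OCCC[C@@]1(C)O[C@@H]1[C@H]2OC(=O)[C@@H](CN(C)C)[C@@H]2C=C | intermediate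
10 | 3-[(2R,3R)-3-{(2S,3S,4R)-4-[(dimethylamino)methyl]-3-ethenyl-5-oxooxolan-2-yl}-2-methyloxiran-2-yl]propanal | O=CCC[C@@]1(C)O[C@@H]1[C@H]2OC(=O)[C@@H](CN(C)C)[C@@H]2C=C | intermediate
11 | methyl (2Z)-2-chloro-5-[(2R,3R)-3-{(2S,3S,4R)-4-[(dimethylamino)methyl]-3-ethenyl-5-oxooxolan-2-yl}-2-methyloxiran-2-yl]pent-2-enoate | COC(=O)/C(Cl)=C/CC[C@@]1(C)O[C@@H]1[C@H]2OC(=O)[C@@H](CN(C)C)[C@@H]2C=C | intermediate
12 | methyl (2Z)-5-[(2R,3R)-3-{(2S,3S,4R)-3-[(1R)-1,2-bis(4,4,5,5-tetramethyl-1,3,2-dioxaborolan-2-yl)ethyl]-4-[(dimethylamino)methyl]-5-oxooxolan-2-yl}-2-methyloxiran-2-yl]-2-chloropent-2-enoate | COC(=O)/C(Cl)=C/CC[C@@]1(C)O[C@@H]1[C@H]2OC(=O)[C@@H](CN(C)C)[C@@H]2[C@H](B3OC(C)(C)C(C)(C)O3)CB4OC(C)(C)C(C)(C)O4 | intermediate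
13 | methyl (1(10)E,4R,5R,6S,7S,8R,11R)-13-(dimethylamino)-4,5-epoxy-8-(4,4,5,5-tetramethyl-1,3,2-dioxaborolan-2-yl)germacr-1(10)-en-12,6-olid-14-oate | COC(=O)/C1=C/CC[C@@]2(C)O[C@@H]2[C@H]3OC(=O)[C@@H](CN(C)C)[C@@H]3[C@H](B4OC(C)(C)C(C)(C)O4)C1 | intermediate
14 | methyl (1(10)E,4R,5R,6S,7R,8R,11R)-13-(dimethylamino)-4,5-epoxy-8-hydroxygermacr-1(10)-en-12,6-olid-14-oate | COC(=O)/C1=C/CC[C@@]2(C)O[C@@H]2[C@H]3OC(=O)[C@@H](CN(C)C)[C@@H]3[C@H](O)C1 | intermediate
15 | methyl (1(10)E,4R,5R,6S,7R,8R,11R)-8-(angeloyloxy)-13-(dimethylamino)-4,5-epoxygermacr-1(10)-en-12,6-olid-14-oate | COC(=O)/C1=C/CC[C@@]2(C)O[C@@H]2[C@H]3OC(=O)[C@@H](CN(C)C)[C@@H]3[C@H](OC(=O)/C(C)=C\C)C1 | intermediate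
16 | methyl (1(10)E,5S,6S,7R,8R,11R)-8-(angeloyloxy)-13-(dimethylamino)-5-hydroxygermacra-1(10),4(15)-dien-12,6-olid-14-oate | COC(=O)/C1=C/CCC(=C)[C@H](O)[C@H]2OC(=O)[C@@H](CN(C)C)[C@@H]2[C@H](OC(=O)/C(C)=C\C)C1 | intermediate
17 | N-methyl ammonium iodide of 16 (13-trimethylammonio group) | COC(=O)/C1=C/CCC(=C)[C@H](O)[C@H]2OC(=O)[C@@H](C[N+](C)(C)C)[C@@H]2[C@H](OC(=O)/C(C)=C\C)C1.[I-] | intermediate
18 | methyl (1(10)E,5S,6S,7R,8R)-8-(angeloyloxy)-5-hydroxygermacra-1(10),4(15),11(13)-trien-12,6-olid-14-oate (CNP0163095.1) | C=C1C(=O)O[C@H]2[C@H]1[C@H](OC(=O)/C(C)=C\C)C/C(C(=O)OC)=C\CCC(=C)[C@@H]2O | target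

**Count and risks**
Total step count: 13. Longest linear sequence: 13 steps (1 to 18).

Steps most likely to fail:

1. Step 10 (proposed new method). What may go wrong:
   - catalyst cross-talk in the single flask (insertion of zerovalent platinum into the C–Cl bond, borylation of that bond by unconsumed diboron);
   - chain growth instead of ring closure;
   - opening of the lactone by the aqueous base;
   - a mismatched facial preference in the diboration.

   Fallback with known reactions, the three events separated and reordered: it sets out from 9. Platinum-catalysed asymmetric diboration of the vinyl group of 9, before any alkenyl halide exists, should give the bis(boronate) silyl ether F1. Swern oxidation as in step 8 should give the bis(boronate) aldehyde F2. The chloro-ylide Wittig reaction of step 9 then gives 12 as an isolated compound. A separate B-alkyl Suzuki–Miyaura macrocyclisation of 12 (Pd(OAc)2, RuPhos, K3PO4, syringe-pump addition) gives 13, and oxidation with NaBO3 comes back to the route at 14.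

2. Step 12. What may go wrong: loss of a C3 hydrogen instead of a C15 hydrogen (endocyclic alkene), reduction of the C4 radical, or deoxygenation to the C4=C5 alkene. Fallback by an ionic instead of a radical opening: it sets out from 15. Me3SiOTf and DBU in toluene (opening at C4, base-induced loss of a C15 proton) should give the allylic trimethylsilyl ether F3. Citric acid in methanol removes the silyl group and comes back to the route at 16.

3. Step 7. What may go wrong: γ-deprotonation of the butenolide by the Grignard reagent with β-opening of the neighbouring epoxide, or attack of the organocopper species on the epoxide. Fallback that separates a neutral vinyl transfer from the Mannich step: it sets out from 8. Rhodium-catalysed conjugate addition (Hayashi–Miyaura) of potassium vinyltrifluoroborate with [Rh(cod)OH]2 in dioxane/H2O should give the trans vinyl lactone F4. Enolisation with LiHMDS at −78 °C and trapping with Eschenmoser's salt comes back to the route at 9.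

**Further compounds**
F1 | step 10 | (3R,4S,5S)-4-[(1R)-1,2-bis(4,4,5,5-tetramethyl-1,3,2-dioxaborolan-2-yl)ethyl]-3-[(dimethylamino)methyl]-5-[(2R,3R)-3-methyl-3-{3-[(triethylsilyl)oxy]propyl}oxiran-2-yl]oxolan-2-one | CC[Si](CC)(CC)OCCC[C@@]1(C)O[C@@H]1[C@H]2OC(=O)[C@@H](CN(C)C)[C@@H]2[C@H](B3OC(C)(C)C(C)(C)O3)CB4OC(C)(C)C(C)(C)O4
F2 | step 10 | 3-[(2R,3R)-3-{(2S,3S,4R)-3-[(1R)-1,2-bis(4,4,5,5-tetramethyl-1,3,2-dioxaborolan-2-yl)ethyl]-4-[(dimethylamino)methyl]-5-oxooxolan-2-yl}-2-methyloxiran-2-yl]propanal | O=CCC[C@@]1(C)O[C@@H]1[C@H]2OC(=O)[C@@H](CN(C)C)[C@@H]2[C@H](B3OC(C)(C)C(C)(C)O3)CB4OC(C)(C)C(C)(C)O4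
F3 | step 12 | 5-O-trimethylsilyl ether of 16 | COC(=O)/C1=C/CCC(=C)[C@H](O[Si](C)(C)C)[C@H]2OC(=O)[C@@H](CN(C)C)[C@@H]2[C@H](OC(=O)/C(C)=C\C)C1
F4 | step 7 | (4R,5S)-4-ethenyl-5-[(2R,3R)-3-methyl-3-{3-[(triethylsilyl)oxy]propyl}oxiran-2-yl]oxolan-2-one | CC[Si](CC)(CC)OCCC[C@@]1(C)O[C@@H]1[C@H]2OC(=O)C[C@@H]2C=C
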